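**Plan**

Labels: heptanoid chain C1–C7 (C1=C2 styrene, C3 stereocentre, C7 benzylic). Ring A is the central oxygenated ring, ring B the enone aryl, ring C the aryl on C1, ring D the aryl on C7.
Cuts, in retrosynthetic order: enone Cα=Cβ (ring B aldehyde), ring A–acetyl, C1=C2 and C1–ring C (back to a C1 aldehyde stored as a lactol), O–CH3, ring A–C3, C2=C3 of an enal, C7–ring D.
Enabling feature: C3 is benzylic to the phloroglucinol-type ring A, lies between two ring A oxygens and is β to C1. It is therefore the β-carbon of a 7-arylhept-2-enal, and a flanking oxygen can reach C1 through a six-membered hemiacetal.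
Forward: ring D is joined to a C6 chain (Suzuki) and extended to the C7 enal (metathesis). Ring A is then attached with closure of the only new, temporary ring (chroman-2-ol). After that the para oxygen is methylated, ring C opens the lactol, ring A is acetylated, C1=C2 is formed, ring B is condensed on and the MOM groups leave.
Stereochemistry: C3 (R) is the only stereocentre and is set by the (S)-diphenylprolinol trimethylsilyl ether catalyst in the Friedel–Crafts step. No later step makes C3 cationic or C3–H acidic enough to exchange, and both alkenes become E in their eliminations.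

Key step: step 4

Remark: the target SMILES corresponds to (R) at C3. The (S)-catalyst is assigned from the usual steric-shielding model of its E-iminium ions, and the equally available (R)-catalyst would serve should the correlation prove opposite.

**Step 1**
Reactants: 1 4-bromophenol
Product: 2 1-bromo-4-(methoxymethoxy)benzene
Conditions: MOMCl, iPr2NEt, CH2Cl2, 0 °C → rt
Reagents that add atoms: chloromethyl methyl ether (MOMCl), COCCl
Why: Williamson-type O-alkylation with the reactive α-chloro ether gives an acetal that tolerates base, organometallics, ruthenium carbenes and amine catalysis and can leave at the end with all other MOM groups.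

**Step 2**
Reactants: 3 1,5-hexadiene; 2 1-bromo-4-(methoxymethoxy)benzene
Product: 5 1-(hex-5-en-1-yl)-4-(methoxymethoxy)benzene, via B-(hex-5-enyl)-9-BBN 4 (not isolated)
Conditions: 9-BBN, 3 (3 equiv), THF, 0 °C → rt, excess 3 evaporated; then 2, PdCl2(dppf) (3 mol %), aq. NaOH (3 M), THF, 65 °C
Reagents that add atoms: none
Why: Anti-Markovnikov hydroboration of one terminus of the diene (used in excess so that the second alkene stays free) followed by B-alkyl Suzuki–Miyaura coupling forges the C7–ring D bond, a standard sp3–sp2 coupling for aryl bromides.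

**Step 3**
Reactants: 5 1-(hex-5-en-1-yl)-4-(methoxymethoxy)benzene; 6 (E)-crotonaldehyde
Product: 7 (E)-7-[4-(methoxymethoxy)phenyl]hept-2-enal
Conditions: 6 (5 equiv), second-generation Hoveyda–Grubbs catalyst (2.5 mol %), CH2Cl2, 40 °C
Reagents that add atoms: none
Why: Olefin cross-metathesis of an unhindered terminal alkene with an electron-poor enal partner favours the cross product and the E-enal under thermodynamic control, with propene escaping as gas.

**Step 4**
Reactants: 7 (E)-7-[4-(methoxymethoxy)phenyl]hept-2-enal; 8 phloroglucinol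
Product: 10 (4R)-4-{4-[4-(methoxymethoxy)phenyl]butyl}chromane-2,5,7-triol (anomeric mixture at C2), via open-chain (3R)-aldehyde 9 (not isolated)
Conditions: 8 (3 equiv), (S)-2-[diphenyl(trimethylsilyloxy)methyl]pyrrolidine (20 mol %), PhCO2H (20 mol %), MeCN, 0 °C, slow addition of 7
Reagents that add atoms: none
Why: The amine and 7 condense (benzoic acid assisting) to the E,s-trans iminium ion, a ring A carbon of 8 attacks its β-carbon C3, and rearomatisation followed by hydrolysis of the enamine frees aldehyde 9 and the catalyst. The closest known reaction type is the diarylprolinol silyl ether catalysed Friedel–Crafts alkylation/hemiacetalisation of electron-rich phenols, naphthols and cyclic 1,3-diones with enals, which gives 4-substituted chroman-2-ols. The single ring closes by reversible 6-exo-trig addition of one of the two equivalent hydroxyls flanking the new bond to the C1 carbonyl, so that only the irrelevant anomeric centre forms as a mixture. The CPh2(OSiMe3) group of the (S)-catalyst covers the Si face of C3, the arene therefore bonds to the Re face, and with the priorities ring A > C2 > C4 > H this is the R configuration needed at C3 (C4 of the chromane). The step needs 1,4- rather than 1,2-attack, which the soft carbon nucleophile and the crowded iminium carbon provide, and mono-alkylation, which a threefold excess of 8 and slow addition of 7 provide, the surplus of 8 being washed out with water. Ring regiochemistry cannot arise because the three CH positions of 8 are equivalent, and the lactol at once masks one flanking oxygen and stores C1 at the aldehyde level for ring C.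

**Step 5**
Reactants: 10 (4R)-4-{4-[4-(methoxymethoxy)phenyl]butyl}chromane-2,5,7-triol
Product: 11 (4R)-7-methoxy-4-{4-[4-(methoxymethoxy)phenyl]butyl}chromane-2,5-diol (anomeric mixture)
Conditions: MeI (1.0 equiv), K2CO3 (1.0 equiv), acetone, 0 °C → rt
Reagents that add atoms: iodomethane, CI
Why: Williamson methylation with one equivalent each of base and MeI should take the C7 hydroxyl, which has two free ortho positions, in preference to the C5 hydroxyl, which is buttressed by the pseudoaxial C4 side chain, while the far less acidic lactol hydroxyl stays protonated and the ring closed.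

**Step 6**
Reactants: 11 (4R)-7-methoxy-4-{4-[4-(methoxymethoxy)phenyl]butyl}chromane-2,5-diol; 2 1-bromo-4-(methoxymethoxy)benzene
Product: 13 2-{(3R)-1-hydroxy-1,7-bis[4-(methoxymethoxy)phenyl]heptan-3-yl}-5-methoxybenzene-1,3-diol (both C1 epimers), via aryl Grignard reagent 12 (not isolated)
Conditions: 2 (3.5 equiv), Mg turnings, THF, 40 °C; then 11, THF, 0 °C → rt; buffered aqueous work-up
Reagents that add atoms: none
Why: In this Grignard addition to a lactol two equivalents deprotonate the C5 and anomeric hydroxyls, the magnesium lactolate opens to the C1 aldehyde and a third equivalent adds, giving both C1 epimers (harmless, since C1 becomes sp2) and leaving C3 untouched.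

**Step 7**
Reactants: 13 2-{(3R)-1-hydroxy-1,7-bis[4-(methoxymethoxy)phenyl]heptan-3-yl}-5-methoxybenzene-1,3-diol
Product: 14 (3R)-3-[4-methoxy-2,6-bis(methoxymethoxy)phenyl]-1,7-bis[4-(methoxymethoxy)phenyl]heptan-1-ol (both C1 epimers)
Conditions: MOMCl (2.4 equiv), K2CO3, acetone, 0 °C → rt
Reagents that add atoms: chloromethyl methyl ether (MOMCl), COCCl
Why: Under carbonate only the two phenols are ionised, so this Williamson-type O-alkylation caps both flanking oxygens chemoselectively, makes ring A locally symmetric and removes the phenol nucleophiles that could otherwise trap an ionised C1 as a 2-arylchromane.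

**Step 8**
Reactants: 14 (3R)-3-[4-methoxy-2,6-bis(methoxymethoxy)phenyl]-1,7-bis[4-(methoxymethoxy)phenyl]heptan-1-ol
Product: 16 1-{3-[(3R)-1-hydroxy-1,7-bis[4-(methoxymethoxy)phenyl]heptan-3-yl]-6-methoxy-2,4-bis(methoxymethoxy)phenyl}ethan-1-one (both C1 epimers), via dilithiated species 15 (not isolated)
Conditions: n-BuLi (2.3 equiv), THF, 0 °C; then MeC(O)N(OMe)Me, −78 → 0 °C
Reagents that add atoms: N-methoxy-N-methylacetamide, CC(=O)N(C)OC
Why: In this directed ortho-metalation the first equivalent of base forms the alkoxide and the second removes a ring A proton flanked by OMe and OMOM (two equivalent sites, cooperative directors, favoured over the singly activated positions of rings C and D), the aryllithium stops at the ketone through the chelated adduct of the amide, and acylating before C1=C2 exists avoids deprotonation of an allylic and benzylic C3–H.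

**Step 9**
Reactants: 16 1-{3-[(3R)-1-hydroxy-1,7-bis[4-(methoxymethoxy)phenyl]heptan-3-yl]-6-methoxy-2,4-bis(methoxymethoxy)phenyl}ethan-1-one
Product: 18 1-{3-[(1E,3R)-1,7-bis[4-(methoxymethoxy)phenyl]hept-1-en-3-yl]-6-methoxy-2,4-bis(methoxymethoxy)phenyl}ethan-1-one, via benzylic mesylate 17 (not isolated)
Conditions: MsCl, Et3N, CH2Cl2, 0 °C; then DBU, rt → 40 °C
Reagents that add atoms: none
Why: Mesylation of the electron-rich benzylic alcohol and base-induced β-elimination can lose only a C2 proton and give the conjugated E-styrene, while the amine bases and the acetyl group already on ring A disfavour capture of C1 by a flanking MOM oxygen.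

**Step 10**
Reactants: 19 4-hydroxybenzaldehyde
Product: 20 4-(methoxymethoxy)benzaldehyde
Conditions: MOMCl, iPr2NEt, CH2Cl2, 0 °C → rt
Reagents that add atoms: chloromethyl methyl ether (MOMCl), COCCl
Why: The same Williamson-type acetal formation masks the phenol, whose phenoxide would otherwise deactivate the aldehyde in the basic condensation.

**Step 11**
Reactants: 18 1-{3-[(1E,3R)-1,7-bis[4-(methoxymethoxy)phenyl]hept-1-en-3-yl]-6-methoxy-2,4-bis(methoxymethoxy)phenyl}ethan-1-one; 20 4-(methoxymethoxy)benzaldehyde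
Product: 21 (2E)-1-{3-[(1E,3R)-1,7-bis[4-(methoxymethoxy)phenyl]hept-1-en-3-yl]-6-methoxy-2,4-bis(methoxymethoxy)phenyl}-3-[4-(methoxymethoxy)phenyl]prop-2-en-1-one
Conditions: KOH, EtOH, rt
Reagents that add atoms: none
Why: Claisen–Schmidt condensation of the methyl ketone enolate with the non-enolisable aldehyde and E1cB loss of water gives the E-enone, all phenols being masked and C3–H far too weakly acidic to exchange in ethanolic hydroxide.

**Step 12**
Reactants: 21 (2E)-1-{3-[(1E,3R)-1,7-bis[4-(methoxymethoxy)phenyl]hept-1-en-3-yl]-6-methoxy-2,4-bis(methoxymethoxy)phenyl}-3-[4-(methoxymethoxy)phenyl]prop-2-en-1-one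
Product: 22 target
Conditions: HCl (1 M in MeOH), 40 °C
Reagents that add atoms: none
Why: Acid-catalysed transacetalisation of the five aryl MOM ethers to methanol should be faster than protonation of a β-alkylstyrene or oxa-Michael closure of the 2'-hydroxychalcone, a margin routinely relied on for MOM-protected alkenyl chalcones, so the pentaphenol should be released with C3 and both E-alkenes intact.

**Compound list**

1 | 4-bromophenol | Oc1ccc(Br)cc1 | starting material
2 | 1-bromo-4-(methoxymethoxy)benzene | COCOc1ccc(Br)cc1 | intermediate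
3 | 1,5-hexadiene | C=CCCC=C | starting material
4 | 9-(hex-5-en-1-yl)-9-borabicyclo[3.3.1]nonane | C=CCCCCB1C2CCCC1CCC2 | intermediate
5 | 1-(hex-5-en-1-yl)-4-(methoxymethoxy)benzene | C=CCCCCc1ccc(OCOC)cc1 | intermediate
6 | (E)-crotonaldehyde | C/C=C/C=O | starting material
7 | (E)-7-[4-(methoxymethoxy)phenyl]hept-2-enal | O=C/C=C/CCCCc1ccc(OCOC)cc1 | intermediate
8 | phloroglucinol | Oc1cc(O)cc(O)c1 | starting material
9 | (3R)-7-[4-(methoxymethoxy)phenyl]-3-(2,4,6-trihydroxyphenyl)heptanal | O=CC[C@@H](CCCCc1ccc(OCOC)cc1)c1c(O)cc(O)cc1O | intermediate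
10 | (4R)-4-{4-[4-(methoxymethoxy)phenyl]butyl}chromane-2,5,7-triol (anomeric mixture at C2) | Oc1cc(O)c2c(c1)OC(O)C[C@H]2CCCCc1ccc(OCOC)cc1 | intermediate
11 | (4R)-7-methoxy-4-{4-[4-(methoxymethoxy)phenyl]butyl}chromane-2,5-diol (anomeric mixture at C2) | COc1cc(O)c2c(c1)OC(O)C[C@H]2CCCCc1ccc(OCOC)cc1 | intermediate
12 | [4-(methoxymethoxy)phenyl]magnesium bromide | COCOc1ccc([Mg]Br)cc1 | intermediate
13 | 2-{(3R)-1-hydroxy-1,7-bis[4-(methoxymethoxy)phenyl]heptan-3-yl}-5-methoxybenzene-1,3-diol (C1 epimers) | COc1cc(O)c([C@@H](CC(O)c2ccc(OCOC)cc2)CCCCc2ccc(OCOC)cc2)c(O)c1 | intermediate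
14 | (3R)-3-[4-methoxy-2,6-bis(methoxymethoxy)phenyl]-1,7-bis[4-(methoxymethoxy)phenyl]heptan-1-ol (C1 epimers) | COc1cc(OCOC)c([C@@H](CC(O)c2ccc(OCOC)cc2)CCCCc2ccc(OCOC)cc2)c(OCOC)c1 | intermediate
15 | lithium alkoxide of 14 lithiated on ring A between OMe and OMOM | COc1cc(OCOC)c([C@@H](CC(O[Li])c2ccc(OCOC)cc2)CCCCc2ccc(OCOC)cc2)c(OCOC)c1[Li] | intermediate
16 | 1-{3-[(3R)-1-hydroxy-1,7-bis[4-(methoxymethoxy)phenyl]heptan-3-yl]-6-methoxy-2,4-bis(methoxymethoxy)phenyl}ethan-1-one (C1 epimers) | COc1cc(OCOC)c([C@@H](CC(O)c2ccc(OCOC)cc2)CCCCc2ccc(OCOC)cc2)c(OCOC)c1C(C)=O | intermediate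
17 | methanesulfonate of the C1 hydroxyl of 16 | COc1cc(OCOC)c([C@@H](CC(OS(C)(=O)=O)c2ccc(OCOC)cc2)CCCCc2ccc(OCOC)cc2)c(OCOC)c1C(C)=O | intermediate
18 | 1-{3-[(1E,3R)-1,7-bis[4-(methoxymethoxy)phenyl]hept-1-en-3-yl]-6-methoxy-2,4-bis(methoxymethoxy)phenyl}ethan-1-one | COc1cc(OCOC)c([C@@H](/C=C/c2ccc(OCOC)cc2)CCCCc2ccc(OCOC)cc2)c(OCOC)c1C(C)=O | intermediate
19 | 4-hydroxybenzaldehyde | O=Cc1ccc(O)cc1 | starting material
20 | 4-(methoxymethoxy)benzaldehyde | COCOc1ccc(C=O)cc1 | intermediate
21 | (2E)-1-{3-[(1E,3R)-1,7-bis[4-(methoxymethoxy)phenyl]hept-1-en-3-yl]-6-methoxy-2,4-bis(methoxymethoxy)phenyl}-3-[4-(methoxymethoxy)phenyl]prop-2-en-1-one | COc1cc(OCOC)c([C@@H](/C=C/c2ccc(OCOC)cc2)CCCCc2ccc(OCOC)cc2)c(OCOC)c1C(=O)/C=C/c1ccc(OCOC)cc1 | intermediate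
22 | (2E)-1-{3-[(1E,3R)-1,7-bis(4-hydroxyphenyl)hept-1-en-3-yl]-2,4-dihydroxy-6-methoxyphenyl}-3-(4-hydroxyphenyl)prop-2-en-1-one | COc1cc(O)c([C@@H](/C=C/c2ccc(O)cc2)CCCCc2ccc(O)cc2)c(O)c1C(=O)/C=C/c1ccc(O)cc1 | target

**Step count**

Total step count: 12.
Longest linear sequence: 11 steps (steps 1–9, 11 and 12, from 4-bromophenol).

**Steps most likely to fail**

**Step 4.** Three processes could hurt this step. Facial selectivity could be eroded by an addition that bypasses the iminium ion. The still electron-rich product ring could be alkylated again. The catalyst could be tied up by the product aldehyde.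

The fallback keeps the ring A–C3 disconnection but replaces catalysis by auxiliary control. It sets out from 5 and comes back at 14, so steps 4 to 7 are bypassed.
- (4S)-4-Phenyl-1,3-oxazolidin-2-one is N-acylated with acryloyl chloride to (4S)-3-acryloyl-4-phenyl-1,3-oxazolidin-2-one F1.
- Cross-metathesis of 5 with it (second-generation Hoveyda–Grubbs catalyst) gives (4S)-3-{(2E)-7-[4-(methoxymethoxy)phenyl]hept-2-enoyl}-4-phenyl-1,3-oxazolidin-2-one F2.
- Commercial 5-methoxyresorcinol is converted with MOMCl into 1-methoxy-3,5-bis(methoxymethoxy)benzene F3.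
- n-BuLi metalates this between the two MOM ethers to [4-methoxy-2,6-bis(methoxymethoxy)phenyl]lithium F4.
- After transmetalation with MgBr2·OEt2 and CuBr·SMe2 the aryl group adds to the magnesium-chelated s-cis enoyl imide on the face away from the auxiliary phenyl group. This gives the (3R)-configured conjugate adduct imide F5.
- LiBH4 releases the auxiliary and gives (3R)-3-[4-methoxy-2,6-bis(methoxymethoxy)phenyl]-7-[4-(methoxymethoxy)phenyl]heptan-1-ol F6.
- Dess–Martin oxidation gives the corresponding (3R)-heptanal F7.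
- Addition of Grignard reagent 12 delivers 14, with the O-methyl group already in place.

**Step 5.** The two phenolic oxygens may be poorly discriminated. Over-methylation is possible, and base-induced opening of the lactol could be followed by methylation of a flanking oxygen.

The fallback amplifies the steric difference with a much larger electrophile and postpones the methylation until only one phenol is left. It sets out from 10 and comes back at 14.
- TIPSCl (1 equiv) and imidazole in DMF should silylate only the unhindered oxygen, giving (4R)-4-{4-[4-(methoxymethoxy)phenyl]butyl}-7-[(triisopropylsilyl)oxy]chromane-2,5-diol F8.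
- Grignard reagent 12 (3.5 equiv) opens the lactol to 2-{(3R)-1-hydroxy-1,7-bis[4-(methoxymethoxy)phenyl]heptan-3-yl}-5-[(triisopropylsilyl)oxy]benzene-1,3-diol F9.
- MOMCl/K2CO3 caps both flanking phenols to give the bis(methoxymethyl) ether of that silyl ether F10.
- TBAF frees 4-{(3R)-1-hydroxy-1,7-bis[4-(methoxymethoxy)phenyl]heptan-3-yl}-3,5-bis(methoxymethoxy)phenol F11.
- Methylation of this lone phenol with MeI/K2CO3 is unambiguous and gives 14.

**Step 12.** A liberated flanking phenol could close under acid onto the styrene or the enone. This would compete with the slow cleavage of the hindered MOM ethers.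

The fallback avoids protic acid by exchanging the protecting groups. It sets out from 21 and comes back at 22.
- TESOTf and 2,2'-bipyridyl in CH2Cl2 (0 °C → rt) convert the aryl MOM ethers into the pentakis(triethylsilyl) ether of the target F12.
- This ether is cleaved with acetic acid-buffered TBAF in THF at 0 °C to 22.

**Further compounds**

F1 | step 4 | (4S)-3-acryloyl-4-phenyl-1,3-oxazolidin-2-one | O=C1OC[C@H](c2ccccc2)N1C(=O)C=C
F2 | step 4 | (4S)-3-{(2E)-7-[4-(methoxymethoxy)phenyl]hept-2-enoyl}-4-phenyl-1,3-oxazolidin-2-one | O=C1OC[C@H](c2ccccc2)N1C(=O)/C=C/CCCCc1ccc(OCOC)cc1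
F3 | step 4 | 1-methoxy-3,5-bis(methoxymethoxy)benzene | COCOc1cc(OC)cc(OCOC)c1
F4 | step 4 | [4-methoxy-2,6-bis(methoxymethoxy)phenyl]lithium | [Li]c1c(OCOC)cc(OC)cc1OCOC
F5 | step 4 | (4S)-3-{(3R)-3-[4-methoxy-2,6-bis(methoxymethoxy)phenyl]-7-[4-(methoxymethoxy)phenyl]heptanoyl}-4-phenyl-1,3-oxazolidin-2-one | O=C1OC[C@H](c2ccccc2)N1C(=O)C[C@@H](CCCCc1ccc(OCOC)cc1)c1c(OCOC)cc(OC)cc1OCOC
F6 | step 4 | (3R)-3-[4-methoxy-2,6-bis(methoxymethoxy)phenyl]-7-[4-(methoxymethoxy)phenyl]heptan-1-ol | OCC[C@@H](CCCCc1ccc(OCOC)cc1)c1c(OCOC)cc(OC)cc1OCOC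
F7 | step 4 | (3R)-3-[4-methoxy-2,6-bis(methoxymethoxy)phenyl]-7-[4-(methoxymethoxy)phenyl]heptanal | O=CC[C@@H](CCCCc1ccc(OCOC)cc1)c1c(OCOC)cc(OC)cc1OCOC
F8 | step 5 | (4R)-4-{4-[4-(methoxymethoxy)phenyl]butyl}-7-[(triisopropylsilyl)oxy]chromane-2,5-diol | CC(C)[Si](Oc1cc(O)c2c(c1)OC(O)C[C@H]2CCCCc1ccc(OCOC)cc1)(C(C)C)C(C)C
F9 | step 5 | 2-{(3R)-1-hydroxy-1,7-bis[4-(methoxymethoxy)phenyl]heptan-3-yl}-5-[(triisopropylsilyl)oxy]benzene-1,3-diol | CC(C)[Si](Oc1cc(O)c([C@@H](CC(O)c2ccc(OCOC)cc2)CCCCc2ccc(OCOC)cc2)c(O)c1)(C(C)C)C(C)C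
F10 | step 5 | (3R)-3-{2,6-bis(methoxymethoxy)-4-[(triisopropylsilyl)oxy]phenyl}-1,7-bis[4-(methoxymethoxy)phenyl]heptan-1-ol | CC(C)[Si](Oc1cc(OCOC)c([C@@H](CC(O)c2ccc(OCOC)cc2)CCCCc2ccc(OCOC)cc2)c(OCOC)c1)(C(C)C)C(C)C
F11 | step 5 | 4-{(3R)-1-hydroxy-1,7-bis[4-(methoxymethoxy)phenyl]heptan-3-yl}-3,5-bis(methoxymethoxy)phenol | Oc1cc(OCOC)c([C@@H](CC(O)c2ccc(OCOC)cc2)CCCCc2ccc(OCOC)cc2)c(OCOC)c1
F12 | step 12 | pentakis(triethylsilyl) ether of the target | COc1cc(O[Si](CC)(CC)CC)c([C@@H](/C=C/c2ccc(O[Si](CC)(CC)CC)cc2)CCCCc2ccc(O[Si](CC)(CC)CC)cc2)c(O[Si](CC)(CC)CC)c1C(=O)/C=C/c1ccc(O[Si](CC)(CC)CC)cc1
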